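The target, 3-(3,4-dimethoxyphenyl)propyl 3-(3,4-dimethoxyphenyl)propanoate, is the ester of 3-(3,4-dimethoxyphenyl)propanol (ring A half) with 3-(3,4-dimethoxyphenyl)propanoic acid (ring B half). The saturated Cα–Cβ (C2–C3) ethylene link between the ester carbonyl and ring B is read as a hydrogenated cinnamate alkene, and that C=C bond is cut by cross-metathesis: Cβ with ring B comes from a 1-propenylveratrole, Cα with the carbonyl from an acrylate. One ruthenium-catalysed step therefore joins the two aromatic halves and forms the only new carbon–carbon bond. Its precursor is the acrylate ester of the ring A propanol, one acylation from commercial material; hydrogenation of the cinnamate then gives the target.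

Key step: step 2

Remark: methyl isoeugenol is taken as its E isomer; any Z isomer present would converge on the same cinnamate, because the propenyl terminus is expelled as propene and the product geometry is set thermodynamically.

Step 1
Reactants: 1 3-(3,4-dimethoxyphenyl)propan-1-ol; 2 acryloyl chloride
Product: 3 3-(3,4-dimethoxyphenyl)propyl acrylate
Conditions: Et3N, BHT (cat.), CH2Cl2, 0 °C to rt; aq. NaHCO3 work-up
Reagents that add atoms: none
Why: O-acylation of an unhindered primary alcohol with an acid chloride and amine base (nucleophilic acyl substitution) should be fast at 0 °C, the aryl methyl ethers are inert, and the low temperature with a trace of radical inhibitor should keep the acrylate from polymerising.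

Step 2
Reactants: 3 3-(3,4-dimethoxyphenyl)propyl acrylate; 4 (E)-methyl isoeugenol [(E)-1,2-dimethoxy-4-(prop-1-en-1-yl)benzene], used in modest excess and added in two portions
Product: 5 3-(3,4-dimethoxyphenyl)propyl (E)-3-(3,4-dimethoxyphenyl)prop-2-enoate (the E-cinnamate)
Conditions: second-generation Grubbs catalyst RuCl2(H2IMes)(PCy3)(=CHPh) (5 mol %), CH2Cl2, 40 °C, slow argon sweep
Reagents that add atoms: none
Why: Olefin cross-metathesis by the metallacyclobutane mechanism: after phosphine loss the ruthenium alkylidene engages the electron-rich propenyl group of 4 and becomes the 3,4-dimethoxybenzylidene complex, which adds across the terminal C=C of 3 in a [2+2] sense, and cycloreversion of the ruthenacyclobutane releases 5 and a ruthenium methylidene that re-enters the cycle through 4, the two discarded termini leaving together as propene. The closest known reaction type is the cross-metathesis of styrenes and 1-propenylarenes with acrylate esters catalysed by N-heterocyclic-carbene ruthenium benzylidenes. No ring is closed and no stereocenter is formed; the Cα=Cβ double bond of the acid half is the only new skeletal bond. The step needs cross-coupling over homo-coupling and E geometry. Cross-selectivity should follow from the electronic mismatch of the partners: the acrylate self-couples sluggishly and forms an enoate carbene only reluctantly, whereas the methyl-capped internal alkene of 4 dimerises to the stilbene more slowly than a free styrene would, so the arylidene should be intercepted mainly by the unhindered acrylate, and escape of propene drives the exchange forward. E geometry should follow from the thermodynamic preference for the conjugated β-aryl acrylate, reinforced by secondary metathesis.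

Step 3
Reactants: 5 3-(3,4-dimethoxyphenyl)propyl (E)-3-(3,4-dimethoxyphenyl)prop-2-enoate
Product: 6 3-(3,4-dimethoxyphenyl)propyl 3-(3,4-dimethoxyphenyl)propanoate
Conditions: H2 (1 atm), 10% Pd/C, EtOAc, rt (5 first passed through silica to strip ruthenium residues)
Reagents that add atoms: none
Why: Heterogeneous catalytic hydrogenation of a conjugated disubstituted alkene over Pd/C should saturate Cα=Cβ cleanly, since the ester oxygen sits on a non-benzylic propyl carbon and the arenes and aryl methyl ethers are untouched at ambient pressure; no stereocenter is created.

Compound list
1 | 3-(3,4-dimethoxyphenyl)propan-1-ol | COc1ccc(CCCO)cc1OC | starting material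
2 | acryloyl chloride (prop-2-enoyl chloride) | C=CC(=O)Cl | starting material
3 | 3-(3,4-dimethoxyphenyl)propyl acrylate | C=CC(=O)OCCCc1ccc(OC)c(OC)c1 | intermediate
4 | (E)-methyl isoeugenol, (E)-1,2-dimethoxy-4-(prop-1-en-1-yl)benzene | C/C=C/c1ccc(OC)c(OC)c1 | starting material
5 | 3-(3,4-dimethoxyphenyl)propyl (E)-3-(3,4-dimethoxyphenyl)prop-2-enoate | COc1ccc(CCCOC(=O)/C=C/c2ccc(OC)c(OC)c2)cc1OC | intermediate
6 | 3-(3,4-dimethoxyphenyl)propyl 3-(3,4-dimethoxyphenyl)propanoate | COc1ccc(CCCOC(=O)CCc2ccc(OC)c(OC)c2)cc1OC | target

Total step count: 3. Longest linear sequence: 3 steps (1 → 3 → 5 → 6).

Steps most likely to fail

Step 2 is the riskiest. Self-metathesis of the propenylarene to the symmetrical stilbene may outrun the cross reaction, and the ruthenium carbene may decay in the presence of the acrylate, so that conversion stalls with 3 left over. The fallback sets out from 3 and forms the ring B–Cβ bond instead of the Cα=Cβ bond: a Mizoroki–Heck arylation of 3 with 4-iodo-1,2-dimethoxybenzene (COc1ccc(I)cc1OC) under Pd(OAc)2, P(o-tol)3, Et3N in DMF at 90 °C. Oxidative addition of the aryl iodide to zerovalent palladium, syn carbopalladation of the acrylate and syn β-hydride elimination should give the E-cinnamate directly. The fallback comes back to the route at 5 and makes no further compound on the way (F0).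

Step 3 is next. The hydrogenation may stall through poisoning of the palladium surface by ruthenium or phosphine residues carried over from the metathesis, and forcing it with pressure would invite slow reduction of the electron-rich arenes. The fallback sets out from 5 and uses a metal-free diimide reduction: TsNHNH2 and NaOAc in DME/H2O at reflux generate HN=NH, which transfers both hydrogens to the C=C bond in a concerted syn fashion without touching the ester, the ethers or the arenes. It comes back to the route at 6 and makes no further compound on the way (F0).

Step 1 is the least risky. During acylation or work-up the acryloyl unit may polymerise or take up chloride or amine by conjugate addition, eroding the yield of the acrylate. The fallback sets out from 1 and carries the acrylate in masked form: acylation with 3-chloropropanoyl chloride (ClCCC(=O)Cl) and pyridine in CH2Cl2 at 0 °C should give 3-(3,4-dimethoxyphenyl)propyl 3-chloropropanoate F1. Treatment of this ester with Et3N in CH2Cl2 at reflux should then unveil the alkene by E1cB dehydrochlorination, and the fallback comes back to the route at 3.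

Further compounds
F0 | step 2 | none | none
F0 | step 3 | none | none
F1 | step 1 | 3-(3,4-dimethoxyphenyl)propyl 3-chloropropanoate | COc1ccc(CCCOC(=O)CCCl)cc1OC
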